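**Plan**
1. Retrosynthetic cuts: (a) the aryl–Cβ bond of the enone (Heck disconnection to an aryl bromide and an aryl vinyl ketone); (b) the C2–aryl bond of the 2H-chromene, back to a planar 3-arylbenzopyrylium cation (stored as its 2-ethoxy acetal) and an arylboronate; (c) both ring bonds of C3 (C2–C3 and C3–C4), which removes C3 with its aryl group as an aryl(chloro)carbene and leaves a 6-silyloxybenzofuran.
2. Enabling feature: O1, C2, C4, C4a and C8a of the pyran ring are the furan ring of a benzofuran on ring A, whose O1–C2=C3 enol ether accepts the carbene. C3 of the chromene is the only pyran atom outside that furan, is sp2 and carries the aryl group. The O1 lone pair stabilises charge at C2, so the chlorocyclopropane opens with strain release to the aromatic benzopyrylium (five- to six-membered ring expansion).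
3. Forward order: chlorodiazirine, silyloxybenzofuran and vinyl ketone are prepared; carbene transfer and ring expansion build the pyran ring and the C3–aryl junction in one operation; arylation at C2; Heck reaction attaches the chalcone chain; global desilylation.
4. Stereochemistry: the single stereocenter C2 (S) is set by catalyst-controlled, enantioconvergent aryl transfer to the achiral benzopyrylium formed from the racemic acetal. The (E)-alkene comes from syn-insertion and syn-β-hydride elimination in the Heck step. Silyl ethers and a buffered fluoride finish protect C2 from ring-opening racemization.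

Key step: step 5

Remark: C2 of the target is read as (S); a 2-(4-hydroxyphenyl)-2H-chromene can open reversibly at O1–C2 under light, strong acid or phenoxide-forming base, so all phenols are carried as silyl ethers, and the C3–aryl axis (one ortho substituent) is taken as freely rotating.

**Step 1**
Reactants: 1 5-bromo-2-hydroxybenzonitrile
Product: 2 5-bromo-2-[(triisopropylsilyl)oxy]benzonitrile
Conditions: TIPSCl, imidazole, DMF, rt
Reagents that add atoms: chlorotriisopropylsilane, CC(C)[Si](Cl)(C(C)C)C(C)C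
Why: Standard imidazole-mediated O-silylation of the acidic ortho-cyanophenol; the triisopropylsilyl ether has no activated C–H bond next to oxygen for the later carbene and should withstand the base and acid of steps 2 and 3.

**Step 2**
Reactants: 2 5-bromo-2-[(triisopropylsilyl)oxy]benzonitrile
Product: 4 5-bromo-2-[(triisopropylsilyl)oxy]benzamidine hydrochloride, via lithium silylamidinate 3 (not isolated)
Conditions: LiN(SiMe3)2, THF, 0 °C → rt; then HCl (4 M in dioxane), 0 °C
Reagents that add atoms: lithium bis(trimethylsilyl)amide, [Li]N([Si](C)(C)C)[Si](C)(C)C; hydrogen chloride, Cl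
Why: Addition of the silylamide to the nitrile gives the N-silylated amidinate 3, which anhydrous HCl desilylates to the amidinium chloride (standard amidine synthesis from nitriles), the bulky aryl silyl ether being expected to survive brief cold anhydrous acid.

**Step 3**
Reactants: 4 5-bromo-2-[(triisopropylsilyl)oxy]benzamidine hydrochloride
Product: 5 3-{5-bromo-2-[(triisopropylsilyl)oxy]phenyl}-3-chloro-3H-diazirine
Conditions: aq NaOCl, LiCl, DMSO/pentane, 0 °C → rt, dark; pentane solution kept cold and used at once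
Reagents that add atoms: sodium hypochlorite, [Na+].[O-]Cl
Why: Graham oxidation, in which double N-chlorination of the amidine, base-induced N–N ring closure and chloride exchange give the 3-chloro-3H-diazirine, the biphasic medium extracting the product away from the aqueous base that could attack the silyl ether.

**Step 4**
Reactants: 6 benzofuran-6-ol
Product: 7 (benzofuran-6-yloxy)triisopropylsilane
Conditions: TIPSCl, imidazole, DMF, rt
Reagents that add atoms: chlorotriisopropylsilane, CC(C)[Si](Cl)(C(C)C)C(C)C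
Why: Standard phenol silylation; the silyloxy group later becomes the 7-oxygen that stabilises the benzopyrylium cation.

**Step 5**
Reactants: 5 3-{5-bromo-2-[(triisopropylsilyl)oxy]phenyl}-3-chloro-3H-diazirine; 7 (benzofuran-6-yloxy)triisopropylsilane
Product: 11 rac-3-{5-bromo-2-[(triisopropylsilyl)oxy]phenyl}-2-ethoxy-7-[(triisopropylsilyl)oxy]-2H-chromene, via aryl(chloro)carbene 8 (not isolated), via chlorocyclopropane adduct 9 (not isolated), via 3-arylchromenylium chloride 10 (not isolated)
Conditions: 7 (2 equiv, ≥1 M), 4 Å molecular sieves, MeCN, 45 °C, dark; then EtOH, Et3N, 0 °C → rt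
Reagents that add atoms: ethanol, CCO
Why: Proposed new method: thermolysis of 5 releases N2 and the singlet aryl(chloro)carbene 8, which adds in a concerted [2+1] cheletropic cycloaddition to the electron-rich enol-ether C2=C3 bond of 7 (used in excess and concentrated so that addition outruns azine formation, dimerization or insertion into the ortho silyl group) and closes the cis-fused cyclopropane of 9. Strain release then drives a disrotatory two-electron electrocyclic opening of the chlorocyclopropane with loss of chloride, pushed by the O1 lone pair and the donor aryl group; only the old C2–C3 bond can break, so the five-membered furan ring becomes the six-membered aromatic benzopyrylium 10, in which the carbene carbon is C3 and already carries the aryl group. Ethanol then adds to C2 to give the acetal 11. The closest known reaction types are the Ciamician–Dennstedt-type single-carbon insertion of chlorodiazirine-derived aryl(chloro)carbenes into indoles and pyrroles and the dihalocarbene ring expansion of benzofurans to 3-halo-2H-chromenes; new is the use of an aryl(chloro)carbene on a benzofuran with capture of the oxocarbenium ion as an O,O-acetal. No stereocenter has to be controlled, because both cyclopropane diastereomers of 9 (the exo-chloro one by ionization assisted by the electron-rich aryl group) converge on planar 10 and the racemic acetal center of 11 is erased in step 6. The step needs chemoselectivity for the furan C2=C3 bond, secured because it is the only non-benzenoid π bond in either partner, and ethanol capture at C2 and not C4, secured by the anomeric stabilization of the acetal under reversible conditions (either regioisomer would ionize to the same cation in step 6).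

**Step 6**
Reactants: 11 rac-3-{5-bromo-2-[(triisopropylsilyl)oxy]phenyl}-2-ethoxy-7-[(triisopropylsilyl)oxy]-2H-chromene; 12 {4-[(tert-butyldimethylsilyl)oxy]phenyl}boronic acid
Product: 14 (2S)-3-{5-bromo-2-[(triisopropylsilyl)oxy]phenyl}-2-{4-[(tert-butyldimethylsilyl)oxy]phenyl}-7-[(triisopropylsilyl)oxy]-2H-chromene, via diethyl arylboronate 13 (not isolated)
Conditions: 12, EtOH, 4 Å molecular sieves, rt, then evaporation; 11, chiral tartaric acid monoamide (α,β-dihydroxy acid) catalyst (10 mol %, e.g. the N,N-dibenzylamide), Yb(OTf)3 (9 mol %), EtOAc, −20 → 4 °C, dark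
Reagents that add atoms: none
Why: Chiral Brønsted acid/Lewis acid-catalyzed addition of aryl boronates to 2H-chromene acetals, in which both enantiomers of 11 ionize to the same achiral benzopyrylium, the departing ethoxide is taken up by the catalyst-bound dioxaborolane, and the aryl group is delivered from that chiral borate within the ion pair to C2, so that the catalyst alone fixes the (S) configuration (the catalyst antipode, from L- or D-tartaric acid, is to be assigned in a pilot run).

**Step 7**
Reactants: 15 1-(2,4-dihydroxyphenyl)ethan-1-one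
Product: 16 1-{2,4-bis[(triisopropylsilyl)oxy]phenyl}ethan-1-one
Conditions: NaH (2.2 equiv), TIPSCl (2.3 equiv), THF, 0 °C → rt
Reagents that add atoms: chlorotriisopropylsilane, CC(C)[Si](Cl)(C(C)C)C(C)C
Why: Deprotonation of both phenols (the chelated 2'-OH included) and O-silylation of the phenoxides masks them, so that the later vinyl ketone cannot cyclize by intramolecular oxa-Michael addition.

**Step 8**
Reactants: 16 1-{2,4-bis[(triisopropylsilyl)oxy]phenyl}ethan-1-one
Product: 17 1-{2,4-bis[(triisopropylsilyl)oxy]phenyl}prop-2-en-1-one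
Conditions: (CH2O)n, i-Pr2NH·CF3CO2H, CF3CO2H (cat.), THF, reflux; product stored cold over BHT and used promptly
Reagents that add atoms: paraformaldehyde (as formaldehyde), C=O
Why: Mannich-type direct α-methylenation of an aryl methyl ketone, in which the ammonium salt and formaldehyde give an iminium ion that the ketone enol attacks, and the β-aminoketone eliminates the amine to leave the vinyl ketone.

**Step 9**
Reactants: 14 (2S)-3-{5-bromo-2-[(triisopropylsilyl)oxy]phenyl}-2-{4-[(tert-butyldimethylsilyl)oxy]phenyl}-7-[(triisopropylsilyl)oxy]-2H-chromene; 17 1-{2,4-bis[(triisopropylsilyl)oxy]phenyl}prop-2-en-1-one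
Product: 18 (E)-1-{2,4-bis[(triisopropylsilyl)oxy]phenyl}-3-{3-[(2S)-2-{4-[(tert-butyldimethylsilyl)oxy]phenyl}-7-[(triisopropylsilyl)oxy]-2H-chromen-3-yl]-4-[(triisopropylsilyl)oxy]phenyl}prop-2-en-1-one
Conditions: Pd2(dba)3 (2.5 mol %), P(t-Bu)3 (6 mol %), Cy2NMe, dioxane, rt → 40 °C, dark
Reagents that add atoms: none
Why: Mizoroki–Heck reaction, in which oxidative addition of the aryl bromide to zerovalent palladium, syn-carbopalladation of the terminal enone carbon and syn-β-hydride elimination give the (E)-enone, the bulky electron-rich phosphine allowing a temperature low enough to leave C2 untouched and the hindered chromene alkene not competing.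

**Step 10**
Reactants: 18 (E)-1-{2,4-bis[(triisopropylsilyl)oxy]phenyl}-3-{3-[(2S)-2-{4-[(tert-butyldimethylsilyl)oxy]phenyl}-7-[(triisopropylsilyl)oxy]-2H-chromen-3-yl]-4-[(triisopropylsilyl)oxy]phenyl}prop-2-en-1-one
Product: 19 (E)-1-(2,4-dihydroxyphenyl)-3-{4-hydroxy-3-[(2S)-7-hydroxy-2-(4-hydroxyphenyl)-2H-chromen-3-yl]phenyl}prop-2-en-1-one
Conditions: Bu4NF, AcOH (1:1, 6 equiv), THF, 0 °C, dark
Reagents that add atoms: none
Why: Fluoride-mediated cleavage of all five aryl silyl ethers, the acetic acid buffer keeping the liberated phenols protonated so that neither oxa-Michael closure of the 2'-hydroxychalcone nor quinone-methide ring opening at C2 should be triggered.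

**Compound list**
1 | 5-bromo-2-hydroxybenzonitrile | N#Cc1cc(Br)ccc1O | starting material
2 | 5-bromo-2-[(triisopropylsilyl)oxy]benzonitrile | N#Cc1cc(Br)ccc1O[Si](C(C)C)(C(C)C)C(C)C | intermediate
3 | lithium N,N'-bis(trimethylsilyl)-5-bromo-2-[(triisopropylsilyl)oxy]benzamidinate | [Li]N(C(=N[Si](C)(C)C)c1cc(Br)ccc1O[Si](C(C)C)(C(C)C)C(C)C)[Si](C)(C)C | intermediate
4 | 5-bromo-2-[(triisopropylsilyl)oxy]benzamidine hydrochloride | Cl.NC(=N)c1cc(Br)ccc1O[Si](C(C)C)(C(C)C)C(C)C | intermediate
5 | 3-{5-bromo-2-[(triisopropylsilyl)oxy]phenyl}-3-chloro-3H-diazirine | ClC1(N=N1)c1cc(Br)ccc1O[Si](C(C)C)(C(C)C)C(C)C | intermediate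
6 | benzofuran-6-ol | Oc1ccc2ccoc2c1 | starting material
7 | (benzofuran-6-yloxy)triisopropylsilane | CC(C)[Si](Oc1ccc2ccoc2c1)(C(C)C)C(C)C | intermediate
8 | {5-bromo-2-[(triisopropylsilyl)oxy]phenyl}(chloro)carbene | Cl[C]c1cc(Br)ccc1O[Si](C(C)C)(C(C)C)C(C)C | intermediate
9 | 1-{5-bromo-2-[(triisopropylsilyl)oxy]phenyl}-1-chloro-4-[(triisopropylsilyl)oxy]-1a,6b-dihydro-1H-cyclopropa[b]benzofuran (cis-fused, racemic, exo/endo-chloro mixture) | ClC1(c2cc(Br)ccc2O[Si](C(C)C)(C(C)C)C(C)C)C2Oc3cc(O[Si](C(C)C)(C(C)C)C(C)C)ccc3C12 | intermediate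
10 | 3-{5-bromo-2-[(triisopropylsilyl)oxy]phenyl}-7-[(triisopropylsilyl)oxy]chromenylium chloride | CC(C)[Si](Oc1ccc2cc(-c3cc(Br)ccc3O[Si](C(C)C)(C(C)C)C(C)C)c[o+]c2c1)(C(C)C)C(C)C.[Cl-] | intermediate
11 | rac-3-{5-bromo-2-[(triisopropylsilyl)oxy]phenyl}-2-ethoxy-7-[(triisopropylsilyl)oxy]-2H-chromene | CCOC1Oc2cc(O[Si](C(C)C)(C(C)C)C(C)C)ccc2C=C1c1cc(Br)ccc1O[Si](C(C)C)(C(C)C)C(C)C | intermediate
12 | {4-[(tert-butyldimethylsilyl)oxy]phenyl}boronic acid | OB(O)c1ccc(O[Si](C)(C)C(C)(C)C)cc1 | starting material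
13 | diethyl {4-[(tert-butyldimethylsilyl)oxy]phenyl}boronate | CCOB(OCC)c1ccc(O[Si](C)(C)C(C)(C)C)cc1 | intermediate
14 | (2S)-3-{5-bromo-2-[(triisopropylsilyl)oxy]phenyl}-2-{4-[(tert-butyldimethylsilyl)oxy]phenyl}-7-[(triisopropylsilyl)oxy]-2H-chromene | Brc1ccc(O[Si](C(C)C)(C(C)C)C(C)C)c(c1)C1=Cc2ccc(O[Si](C(C)C)(C(C)C)C(C)C)cc2O[C@H]1c1ccc(O[Si](C)(C)C(C)(C)C)cc1 | intermediate
15 | 1-(2,4-dihydroxyphenyl)ethan-1-one | CC(=O)c1ccc(O)cc1O | starting material
16 | 1-{2,4-bis[(triisopropylsilyl)oxy]phenyl}ethan-1-one | CC(=O)c1ccc(O[Si](C(C)C)(C(C)C)C(C)C)cc1O[Si](C(C)C)(C(C)C)C(C)C | intermediate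
17 | 1-{2,4-bis[(triisopropylsilyl)oxy]phenyl}prop-2-en-1-one | C=CC(=O)c1ccc(O[Si](C(C)C)(C(C)C)C(C)C)cc1O[Si](C(C)C)(C(C)C)C(C)C | intermediate
18 | (E)-1-{2,4-bis[(triisopropylsilyl)oxy]phenyl}-3-{3-[(2S)-2-{4-[(tert-butyldimethylsilyl)oxy]phenyl}-7-[(triisopropylsilyl)oxy]-2H-chromen-3-yl]-4-[(triisopropylsilyl)oxy]phenyl}prop-2-en-1-one | O=C(/C=C/c1ccc(O[Si](C(C)C)(C(C)C)C(C)C)c(C2=Cc3ccc(O[Si](C(C)C)(C(C)C)C(C)C)cc3O[C@H]2c2ccc(O[Si](C)(C)C(C)(C)C)cc2)c1)c1ccc(O[Si](C(C)C)(C(C)C)C(C)C)cc1O[Si](C(C)C)(C(C)C)C(C)C | intermediate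
19 | (E)-1-(2,4-dihydroxyphenyl)-3-{4-hydroxy-3-[(2S)-7-hydroxy-2-(4-hydroxyphenyl)-2H-chromen-3-yl]phenyl}prop-2-en-1-one | O=C(/C=C/c1ccc(O)c(C2=Cc3ccc(O)cc3O[C@H]2c2ccc(O)cc2)c1)c1ccc(O)cc1O | target

**Summary**
Total step count: 10. Longest linear sequence: 7 steps (steps 1, 2, 3, 5, 6, 9, 10).

**Steps most likely to fail**

Step 5 (Proposed new method). The carbene may be consumed by azine formation with unreacted diazirine, by dimerization or by insertion into the neighbouring silyl group before it meets the only moderately nucleophilic benzofuran. The exo-chloro cyclopropane may ionize too slowly, and the 7-silyl group of the cation may be transferred to chloride. The fallback keeps the ring expansion but uses known dihalocarbene chemistry and a later cross-coupling; it sets out from 7 and comes back at 11, and it also bypasses steps 1 to 3. Dibromocarbene (CHBr3, KOt-Bu, hexane, −20 °C → rt) should add to the C2=C3 bond of 7 to give 1,1-dibromo-4-[(triisopropylsilyl)oxy]-1a,6b-dihydro-1H-cyclopropa[b]benzofuran F1. On warming this should open to 3-bromo-7-[(triisopropylsilyl)oxy]chromenylium bromide F2, and EtOH/Et3N should convert that into rac-3-bromo-2-ethoxy-7-[(triisopropylsilyl)oxy]-2H-chromene F3. Miyaura borylation of the alkenyl bromide (B2pin2, PdCl2(PPh3)2, PPh3, KOPh, toluene, 50 °C) should give rac-2-ethoxy-3-(4,4,5,5-tetramethyl-1,3,2-dioxaborolan-2-yl)-7-[(triisopropylsilyl)oxy]-2H-chromene F4. Commercial 4-bromo-2-iodophenol is silylated (TIPSCl, imidazole, DMF) to (4-bromo-2-iodophenoxy)triisopropylsilane F5. An iodide-selective Suzuki–Miyaura coupling of F4 with F5 (Pd(PPh3)4, K3PO4, dioxane/H2O, 50 °C) should leave the aryl bromide untouched and deliver 11.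

Step 6. The aryl transfer may be slow or poorly enantioselective because C2 is flanked by the twisted ortho-silyloxyaryl group at C3, and attack at C4 may compete. The fallback gives up catalyst control for racemic synthesis and resolution; it sets out from 11 and comes back at 14. Commercial (4-bromophenoxy)(tert-butyl)dimethylsilane and Mg in THF give {4-[(tert-butyldimethylsilyl)oxy]phenyl}magnesium bromide F6. F6 should displace the ethoxy group of 11 at C2 (toluene/THF, 0 °C → rt; Grignard substitution of 2-alkoxy-2H-chromenes) to give 14 together with its mirror image, (2R)-3-{5-bromo-2-[(triisopropylsilyl)oxy]phenyl}-2-{4-[(tert-butyldimethylsilyl)oxy]phenyl}-7-[(triisopropylsilyl)oxy]-2H-chromene F7. Preparative chromatography on a chiral stationary phase (supercritical CO2/alcohol) would then separate 14 from F7.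

Step 9. The vinyl ketone may polymerize, oxidative addition into the electron-rich aryl bromide may be sluggish, and a palladium hydride may move the chromene double bond into the achiral 4H-position. The fallback replaces the palladium coupling by a polar aldol sequence; it sets out from 14 and 16 and comes back at 18. Bromine–lithium exchange on 14 (n-BuLi, THF, −78 °C) should give {3-[(2S)-2-{4-[(tert-butyldimethylsilyl)oxy]phenyl}-7-[(triisopropylsilyl)oxy]-2H-chromen-3-yl]-4-[(triisopropylsilyl)oxy]phenyl}lithium F8. Quenching with DMF should give 3-[(2S)-2-{4-[(tert-butyldimethylsilyl)oxy]phenyl}-7-[(triisopropylsilyl)oxy]-2H-chromen-3-yl]-4-[(triisopropylsilyl)oxy]benzaldehyde F9. Ketone 16 is deprotonated with LiN(SiMe3)2 (THF, −78 °C) to lithium 1-{2,4-bis[(triisopropylsilyl)oxy]phenyl}ethen-1-olate F10. F10 should add to F9 to give, after aqueous quench, the β-hydroxy ketone 1-{2,4-bis[(triisopropylsilyl)oxy]phenyl}-3-hydroxy-3-{3-[(2S)-2-{4-[(tert-butyldimethylsilyl)oxy]phenyl}-7-[(triisopropylsilyl)oxy]-2H-chromen-3-yl]-4-[(triisopropylsilyl)oxy]phenyl}propan-1-one F11 (carbinol epimers). MsCl/Et3N (CH2Cl2, 0 °C) should convert F11 into the corresponding methanesulfonate F12, and DBU should eliminate F12 to the (E)-enone 18.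

**Further compounds**
F1 | step 5 | 1,1-dibromo-4-[(triisopropylsilyl)oxy]-1a,6b-dihydro-1H-cyclopropa[b]benzofuran | BrC1(Br)C2Oc3cc(O[Si](C(C)C)(C(C)C)C(C)C)ccc3C12
F2 | step 5 | 3-bromo-7-[(triisopropylsilyl)oxy]chromenylium bromide | CC(C)[Si](Oc1ccc2cc(Br)c[o+]c2c1)(C(C)C)C(C)C.[Br-]
F3 | step 5 | rac-3-bromo-2-ethoxy-7-[(triisopropylsilyl)oxy]-2H-chromene | CCOC1Oc2cc(O[Si](C(C)C)(C(C)C)C(C)C)ccc2C=C1Br
F4 | step 5 | rac-2-ethoxy-3-(4,4,5,5-tetramethyl-1,3,2-dioxaborolan-2-yl)-7-[(triisopropylsilyl)oxy]-2H-chromene | CCOC1Oc2cc(O[Si](C(C)C)(C(C)C)C(C)C)ccc2C=C1B1OC(C)(C)C(C)(C)O1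
F5 | step 5 | (4-bromo-2-iodophenoxy)triisopropylsilane | CC(C)[Si](Oc1ccc(Br)cc1I)(C(C)C)C(C)C
F6 | step 6 | {4-[(tert-butyldimethylsilyl)oxy]phenyl}magnesium bromide | CC(C)(C)[Si](C)(C)Oc1ccc([Mg]Br)cc1
F7 | step 6 | (2R)-3-{5-bromo-2-[(triisopropylsilyl)oxy]phenyl}-2-{4-[(tert-butyldimethylsilyl)oxy]phenyl}-7-[(triisopropylsilyl)oxy]-2H-chromene | Brc1ccc(O[Si](C(C)C)(C(C)C)C(C)C)c(c1)C1=Cc2ccc(O[Si](C(C)C)(C(C)C)C(C)C)cc2O[C@@H]1c1ccc(O[Si](C)(C)C(C)(C)C)cc1
F8 | step 9 | {3-[(2S)-2-{4-[(tert-butyldimethylsilyl)oxy]phenyl}-7-[(triisopropylsilyl)oxy]-2H-chromen-3-yl]-4-[(triisopropylsilyl)oxy]phenyl}lithium | [Li]c1ccc(O[Si](C(C)C)(C(C)C)C(C)C)c(c1)C1=Cc2ccc(O[Si](C(C)C)(C(C)C)C(C)C)cc2O[C@H]1c1ccc(O[Si](C)(C)C(C)(C)C)cc1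
F9 | step 9 | 3-[(2S)-2-{4-[(tert-butyldimethylsilyl)oxy]phenyl}-7-[(triisopropylsilyl)oxy]-2H-chromen-3-yl]-4-[(triisopropylsilyl)oxy]benzaldehyde | O=Cc1ccc(O[Si](C(C)C)(C(C)C)C(C)C)c(c1)C1=Cc2ccc(O[Si](C(C)C)(C(C)C)C(C)C)cc2O[C@H]1c1ccc(O[Si](C)(C)C(C)(C)C)cc1
F10 | step 9 | lithium 1-{2,4-bis[(triisopropylsilyl)oxy]phenyl}ethen-1-olate | [Li]OC(=C)c1ccc(O[Si](C(C)C)(C(C)C)C(C)C)cc1O[Si](C(C)C)(C(C)C)C(C)C
F11 | step 9 | 1-{2,4-bis[(triisopropylsilyl)oxy]phenyl}-3-hydroxy-3-{3-[(2S)-2-{4-[(tert-butyldimethylsilyl)oxy]phenyl}-7-[(triisopropylsilyl)oxy]-2H-chromen-3-yl]-4-[(triisopropylsilyl)oxy]phenyl}propan-1-one | O=C(CC(O)c1ccc(O[Si](C(C)C)(C(C)C)C(C)C)c(c1)C1=Cc2ccc(O[Si](C(C)C)(C(C)C)C(C)C)cc2O[C@H]1c1ccc(O[Si](C)(C)C(C)(C)C)cc1)c1ccc(O[Si](C(C)C)(C(C)C)C(C)C)cc1O[Si](C(C)C)(C(C)C)C(C)C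
F12 | step 9 | methanesulfonate of F11 (3-mesyloxy ketone) | O=C(CC(OS(C)(=O)=O)c1ccc(O[Si](C(C)C)(C(C)C)C(C)C)c(c1)C1=Cc2ccc(O[Si](C(C)C)(C(C)C)C(C)C)cc2O[C@H]1c1ccc(O[Si](C)(C)C(C)(C)C)cc1)c1ccc(O[Si](C(C)C)(C(C)C)C(C)C)cc1O[Si](C(C)C)(C(C)C)C(C)C
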